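**Strategy.** With indene numbering of the target, the cyclohexene ring C3a–C4–C5–C6=C7–C7a is a Diels–Alder retron and is disconnected across C4–C5 and C3a–C7a. A thermal intramolecular Diels–Alder reaction of a linear all-E pentaenyl γ-oxo enoate joins the two fully substituted carbons C4 and C5, closes both rings and sets four stereocentres in one operation, steered only by the C1 methyl stereocentre. The feature exploited is the C6=C7 alkene that lies between ring-fusion carbon C7a and quaternary C5. The precursor is an acyclic keto ester; its C3 carbonyl is afterwards turned into the C2=C3 ethyl alkene through an enol triflate.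

Key step: step 8

Assumption: compounds 1, 3, 6, 8, 11 and 12 are taken as purchasable; the carbinol centre made in step 7 is carried as a mixture of epimers because step 8 removes it.

Step 1
Reactants: 1 (R)-4-(tert-butoxy)-2-methyl-4-oxobutanoic acid
Product: 2 tert-butyl (R)-4-hydroxy-3-methylbutanoate
Conditions: BH3·SMe2, THF, 0 °C to rt; aq. work-up
Reagents that add atoms: none
Why: Borane reduces the free carboxylic acid chemoselectively beside the tert-butyl ester (chemoselective borane reduction), and the stereocentre is not touched.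

Step 2
Reactants: 2 tert-butyl (R)-4-hydroxy-3-methylbutanoate; 3 2-(triphenylphosphoranylidene)propanal
Product: 5 tert-butyl (3R,4E)-3,5-dimethyl-6-oxohex-4-enoate, via tert-butyl (R)-3-methyl-4-oxobutanoate 4 (not isolated)
Conditions: PhI(OAc)2, TEMPO (cat.), CH2Cl2, rt; aq. NaHCO3 wash; then 3, toluene, 80 °C
Reagents that add atoms: 2-(triphenylphosphoranylidene)propanal (3), CC(C=O)=P(c1ccccc1)(c1ccccc1)c1ccccc1
Why: TEMPO/PhI(OAc)2 oxidation stops at the aldehyde, which is used at once to limit epimerisation of its α-stereocentre, and the Wittig reaction of the stabilised formyl ylide should give the (E)-trisubstituted enal.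

Step 3
Reactants: 5 tert-butyl (3R,4E)-3,5-dimethyl-6-oxohex-4-enoate; 6 2-(triphenylphosphoranylidene)butanal
Product: 7 tert-butyl (3R,4E,6E)-7-ethyl-3,5-dimethyl-8-oxoocta-4,6-dienoate
Conditions: toluene, 110 °C
Reagents that add atoms: 2-(triphenylphosphoranylidene)butanal (6), CCC(C=O)=P(c1ccccc1)(c1ccccc1)c1ccccc1
Why: A second Wittig reaction with the ethyl-bearing stabilised ylide homologates the enal to the dienal and should set the new trisubstituted alkene E, which places the ethyl group cis to the rest of the chain.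

Step 4
Reactants: 7 tert-butyl (3R,4E,6E)-7-ethyl-3,5-dimethyl-8-oxoocta-4,6-dienoate; 8 diethyl [(2E)-3-phenylprop-2-en-1-yl]phosphonate
Product: 9 tert-butyl (3R,4E,6E,8E,10E)-7-ethyl-3,5-dimethyl-11-phenylundeca-4,6,8,10-tetraenoate
Conditions: 8, NaN(SiMe3)2, THF, −78 °C; then 7, −78 to 0 °C; aq. NH4Cl
Reagents that add atoms: diethyl [(2E)-3-phenylprop-2-en-1-yl]phosphonate (8), CCOP(=O)(OCC)C/C=C/c1ccccc1
Why: Horner–Wadsworth–Emmons olefination through the α-carbon of the cinnamyl phosphonate anion should give the new disubstituted alkene E and so complete the all-E tetraene.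

Step 5
Reactants: 9 tert-butyl (3R,4E,6E,8E,10E)-7-ethyl-3,5-dimethyl-11-phenylundeca-4,6,8,10-tetraenoate
Product: 10 (3R,4E,6E,8E,10E)-7-ethyl-3,5-dimethyl-11-phenylundeca-4,6,8,10-tetraenal
Conditions: i-Bu2AlH, CH2Cl2, −78 °C; Rochelle salt work-up
Reagents that add atoms: none
Why: Partial ester reduction: at −78 °C the hindered tert-butyl ester gives a stable aluminium hemiacetal that releases the aldehyde only on work-up.

Step 6
Reactants: 11 (E)-3-iodo-2-methylprop-2-enoic acid; 12 2-(trimethylsilyl)ethanol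
Product: 13 2-(trimethylsilyl)ethyl (E)-3-iodo-2-methylprop-2-enoate
Conditions: DCC, DMAP (cat.), CH2Cl2, 0 °C to rt
Reagents that add atoms: 2-(trimethylsilyl)ethanol (12), C[Si](C)(C)CCO
Why: Steglich esterification installs a fluoride-cleavable ester without touching the alkenyl iodide or its E geometry.

Step 7
Reactants: 10 (3R,4E,6E,8E,10E)-7-ethyl-3,5-dimethyl-11-phenylundeca-4,6,8,10-tetraenal; 13 2-(trimethylsilyl)ethyl (E)-3-iodo-2-methylprop-2-enoate
Product: 14 2-(trimethylsilyl)ethyl (2E,6R,7E,9E,11E,13E)-10-ethyl-4-hydroxy-2,6,8-trimethyl-14-phenyltetradeca-2,7,9,11,13-pentaenoate (both C4 epimers)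
Conditions: CrCl2, NiCl2 (cat.), DMSO, rt
Reagents that add atoms: 2-(trimethylsilyl)ethyl (E)-3-iodo-2-methylprop-2-enoate (13), C[Si](C)(C)CCOC(=O)/C(C)=C/I
Why: Nozaki–Hiyama–Kishi reaction: the alkenyl iodide becomes an alkenylchromium species with retention of the E geometry and adds chemoselectively to the aldehyde, and the new carbinol centre forms as a mixture that step 8 erases.

Step 8
Reactants: 14 2-(trimethylsilyl)ethyl (2E,6R,7E,9E,11E,13E)-10-ethyl-4-hydroxy-2,6,8-trimethyl-14-phenyltetradeca-2,7,9,11,13-pentaenoate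
Product: 16 2-(trimethylsilyl)ethyl (1R,3aS,4R,5S,7aS)-5-ethyl-1,4,7-trimethyl-3-oxo-5-[(1E,3E)-4-phenylbuta-1,3-dien-1-yl]-2,3,3a,4,5,7a-hexahydro-1H-indene-4-carboxylate, via pentaenyl γ-oxo ester 15 (not isolated)
Conditions: Dess–Martin periodinane, CH2Cl2, 0 °C to rt; aq. Na2S2O3/NaHCO3 wash; crude 15 in toluene (0.01 M, BHT), 80 °C
Reagents that add atoms: none
Why: Oxidation unmasks the γ-oxo enoate, and on heating 15 should undergo a concerted suprafacial [4+2] cycloaddition between its C7a=C7–C6=C5 diene and its C4=C3a dienophile (product numbering) through a three-atom tether; the closest known reaction type is the type 1 intramolecular Diels–Alder reaction of ester-terminated (E,E)-nona-1,3,8-trienes, which gives trans-fused hydrindenes. The cyclohexene closes by the [4+2] cycloaddition itself (bonds C4–C5 and C3a–C7a), and the cyclopentanone closes as the tether-derived fused ring through the same C3a–C7a bond. C7a is controlled by the C1 stereocentre: A(1,3) strain with the C7 methyl holds C1–H in the diene plane, so the tethered dienophile adds to the face anti to the C1 methyl; C3a follows from the ester-endo, tether-exo transition state, which gives the trans ring fusion. C4 and C5 are fixed by stereospecific suprafacial addition to the (E)-enoate (ester cis to H-3a) and to the (E)-configured ethyl-bearing diene terminus (ethyl inside, dienyl outside). The step needs endo selectivity for the ester over the ketone, which is expected because the tether carbonyl is twisted out of conjugation in a transition state that forms a five-membered ring, and periselectivity for the inner diene, which is the only one the short tether can reach.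

Step 9
Reactants: 16 2-(trimethylsilyl)ethyl (1R,3aS,4R,5S,7aS)-5-ethyl-1,4,7-trimethyl-3-oxo-5-[(1E,3E)-4-phenylbuta-1,3-dien-1-yl]-2,3,3a,4,5,7a-hexahydro-1H-indene-4-carboxylate
Product: 17 2-(trimethylsilyl)ethyl (1S,3aS,4R,5S,7aS)-5-ethyl-1,4,7-trimethyl-5-[(1E,3E)-4-phenylbuta-1,3-dien-1-yl]-3-{[(trifluoromethyl)sulfonyl]oxy}-3a,4,5,7a-tetrahydro-1H-indene-4-carboxylate
Conditions: KN(SiMe3)2, THF, −78 °C; then PhNTf2, −78 to 0 °C; aq. NH4Cl
Reagents that add atoms: N-phenylbis(trifluoromethanesulfonimide), O=S(=O)(N(c1ccccc1)S(=O)(=O)C(F)(F)F)C(F)(F)F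
Why: Kinetic deprotonation should occur at the unhindered C2 methylene and not at the ring-fusion C3a–H next to quaternary C4, and O-sulfonylation traps the enolate as the C2=C3 enol triflate (as with 17-keto steroids) without disturbing the trans ring fusion.

Step 10
Reactants: 17 2-(trimethylsilyl)ethyl (1S,3aS,4R,5S,7aS)-5-ethyl-1,4,7-trimethyl-5-[(1E,3E)-4-phenylbuta-1,3-dien-1-yl]-3-{[(trifluoromethyl)sulfonyl]oxy}-3a,4,5,7a-tetrahydro-1H-indene-4-carboxylate
Product: 18 2-(trimethylsilyl)ethyl (1R,3aR,4R,5S,7aS)-3,5-diethyl-1,4,7-trimethyl-5-[(1E,3E)-4-phenylbuta-1,3-dien-1-yl]-3a,4,5,7a-tetrahydro-1H-indene-4-carboxylate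
Conditions: Et2Zn, Pd(dppf)Cl2 (cat.), THF, 50 °C
Reagents that add atoms: diethylzinc, CC[Zn]CC
Why: Negishi cross-coupling of the enol triflate, in which the wide-bite-angle dppf ligand favours reductive elimination over β-hydride elimination of the ethylpalladium intermediate, should place the ethyl group on C3 with the alkene fixed at C2=C3.

Step 11
Reactants: 18 2-(trimethylsilyl)ethyl (1R,3aR,4R,5S,7aS)-3,5-diethyl-1,4,7-trimethyl-5-[(1E,3E)-4-phenylbuta-1,3-dien-1-yl]-3a,4,5,7a-tetrahydro-1H-indene-4-carboxylate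
Product: 19 (1R,3aR,4R,5S,7aS)-3,5-diethyl-1,4,7-trimethyl-5-[(1E,3E)-4-phenylbuta-1,3-dien-1-yl]-3a,4,5,7a-tetrahydro-1H-indene-4-carboxylic acid
Conditions: Bu4NF, THF, rt to 40 °C; aq. NH4Cl
Reagents that add atoms: none
Why: Fluoride attacks silicon and the 2-(trimethylsilyl)ethyl ester fragments by β-elimination, so the acid is released without any attack at the carbonyl group flanked by two quaternary carbons.

**Compound list**

1 | (R)-4-(tert-butoxy)-2-methyl-4-oxobutanoic acid | CC(C)(C)OC(=O)C[C@@H](C)C(=O)O | starting material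
2 | tert-butyl (R)-4-hydroxy-3-methylbutanoate | CC(C)(C)OC(=O)C[C@@H](C)CO | intermediate
3 | 2-(triphenylphosphoranylidene)propanal | CC(C=O)=P(c1ccccc1)(c1ccccc1)c1ccccc1 | starting material
4 | tert-butyl (R)-3-methyl-4-oxobutanoate | CC(C)(C)OC(=O)C[C@@H](C)C=O | intermediate
5 | tert-butyl (3R,4E)-3,5-dimethyl-6-oxohex-4-enoate | CC(C)(C)OC(=O)C[C@@H](C)/C=C(C)/C=O | intermediate
6 | 2-(triphenylphosphoranylidene)butanal | CCC(C=O)=P(c1ccccc1)(c1ccccc1)c1ccccc1 | starting material
7 | tert-butyl (3R,4E,6E)-7-ethyl-3,5-dimethyl-8-oxoocta-4,6-dienoate | CC(C)(C)OC(=O)C[C@@H](C)/C=C(C)/C=C(CC)/C=O | intermediate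
8 | diethyl [(2E)-3-phenylprop-2-en-1-yl]phosphonate | CCOP(=O)(OCC)C/C=C/c1ccccc1 | starting material
9 | tert-butyl (3R,4E,6E,8E,10E)-7-ethyl-3,5-dimethyl-11-phenylundeca-4,6,8,10-tetraenoate | CC(C)(C)OC(=O)C[C@@H](C)/C=C(C)/C=C(CC)/C=C/C=C/c1ccccc1 | intermediate
10 | (3R,4E,6E,8E,10E)-7-ethyl-3,5-dimethyl-11-phenylundeca-4,6,8,10-tetraenal | O=CC[C@@H](C)/C=C(C)/C=C(CC)/C=C/C=C/c1ccccc1 | intermediate
11 | (E)-3-iodo-2-methylprop-2-enoic acid | OC(=O)/C(C)=C/I | starting material
12 | 2-(trimethylsilyl)ethanol | C[Si](C)(C)CCO | starting material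
13 | 2-(trimethylsilyl)ethyl (E)-3-iodo-2-methylprop-2-enoate | C[Si](C)(C)CCOC(=O)/C(C)=C/I | intermediate
14 | 2-(trimethylsilyl)ethyl (2E,6R,7E,9E,11E,13E)-10-ethyl-4-hydroxy-2,6,8-trimethyl-14-phenyltetradeca-2,7,9,11,13-pentaenoate (both C4 epimers) | C[Si](C)(C)CCOC(=O)/C(C)=C/C(O)C[C@@H](C)/C=C(C)/C=C(CC)/C=C/C=C/c1ccccc1 | intermediate
15 | 2-(trimethylsilyl)ethyl (2E,6R,7E,9E,11E,13E)-10-ethyl-2,6,8-trimethyl-4-oxo-14-phenyltetradeca-2,7,9,11,13-pentaenoate | C[Si](C)(C)CCOC(=O)/C(C)=C/C(=O)C[C@@H](C)/C=C(C)/C=C(CC)/C=C/C=C/c1ccccc1 | intermediate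
16 | 2-(trimethylsilyl)ethyl (1R,3aS,4R,5S,7aS)-5-ethyl-1,4,7-trimethyl-3-oxo-5-[(1E,3E)-4-phenylbuta-1,3-dien-1-yl]-2,3,3a,4,5,7a-hexahydro-1H-indene-4-carboxylate (trans-fused) | O=C1C[C@@H](C)[C@@H]2C(C)=C[C@@](/C=C/C=C/c3ccccc3)(CC)[C@](C)(C(=O)OCC[Si](C)(C)C)[C@@H]12 | intermediate
17 | 2-(trimethylsilyl)ethyl (1S,3aS,4R,5S,7aS)-5-ethyl-1,4,7-trimethyl-5-[(1E,3E)-4-phenylbuta-1,3-dien-1-yl]-3-{[(trifluoromethyl)sulfonyl]oxy}-3a,4,5,7a-tetrahydro-1H-indene-4-carboxylate | O=S(=O)(OC1=C[C@@H](C)[C@@H]2C(C)=C[C@@](/C=C/C=C/c3ccccc3)(CC)[C@](C)(C(=O)OCC[Si](C)(C)C)[C@@H]12)C(F)(F)F | intermediate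
18 | 2-(trimethylsilyl)ethyl (1R,3aR,4R,5S,7aS)-3,5-diethyl-1,4,7-trimethyl-5-[(1E,3E)-4-phenylbuta-1,3-dien-1-yl]-3a,4,5,7a-tetrahydro-1H-indene-4-carboxylate | CCC1=C[C@@H](C)[C@@H]2C(C)=C[C@@](/C=C/C=C/c3ccccc3)(CC)[C@](C)(C(=O)OCC[Si](C)(C)C)[C@@H]12 | intermediate
19 | (1R,3aR,4R,5S,7aS)-3,5-diethyl-1,4,7-trimethyl-5-[(1E,3E)-4-phenylbuta-1,3-dien-1-yl]-3a,4,5,7a-tetrahydro-1H-indene-4-carboxylic acid | CCC1=C[C@@H](C)[C@@H]2C(C)=C[C@@](/C=C/C=C/c3ccccc3)(CC)[C@](C)(C(=O)O)[C@@H]12 | target

Total step count: 11. Longest linear sequence: 10 steps (steps 1–5 and 7–11).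

**Steps most likely to fail**

1. Step 8 (key cycloaddition). What may go wrong is insufficient preference for the ester-endo over the ketone-endo transition state, so that the cis-fused hydrindanone forms beside the trans-fused one, or erosion of facial control. The fallback sets out from 14. The oxidation is postponed and the allylic alcohol itself is heated (toluene, BHT, 110 °C), so that the cycloaddition runs with an sp3 carbinol tether and a dienophile activated by the ester alone, the arrangement for which ester-endo, trans-selective closure is best established. This should give 2-(trimethylsilyl)ethyl (1R,3aS,4R,5S,7aS)-5-ethyl-3-hydroxy-1,4,7-trimethyl-5-[(1E,3E)-4-phenylbuta-1,3-dien-1-yl]-2,3,3a,4,5,7a-hexahydro-1H-indene-4-carboxylate F1 (both C3 epimers). Dess–Martin oxidation of it comes back to the route at 16.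

2. Step 5. What may go wrong is over-reduction to the primary alcohol or incomplete conversion of the hindered tert-butyl ester. The fallback sets out from 9. Exhaustive reduction with LiAlH4 (Et2O, 0 °C) should give (3R,4E,6E,8E,10E)-7-ethyl-3,5-dimethyl-11-phenylundeca-4,6,8,10-tetraen-1-ol F2, and Dess–Martin oxidation of it comes back at 10.

3. Step 4. What may go wrong is ε-deprotonation of the dienal by the phosphonate anion, with loss of the C3 stereocentre or deconjugation, and imperfect E selectivity. The fallback sets out from 7. Takai iodo-olefination (CrCl2, CHI3, THF, 0 °C) should give tert-butyl (3R,4E,6E,8E)-7-ethyl-9-iodo-3,5-dimethylnona-4,6,8-trienoate F3. Suzuki–Miyaura coupling of it with (E)-2-phenylvinylboronic acid (Pd(PPh3)4, aq. K3PO4, THF), which keeps both alkene geometries, comes back at 9 without strong base meeting an enolisable aldehyde.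

Further compounds
F1 | step 8 | 2-(trimethylsilyl)ethyl (1R,3aS,4R,5S,7aS)-5-ethyl-3-hydroxy-1,4,7-trimethyl-5-[(1E,3E)-4-phenylbuta-1,3-dien-1-yl]-2,3,3a,4,5,7a-hexahydro-1H-indene-4-carboxylate (both C3 epimers) | OC1C[C@@H](C)[C@@H]2C(C)=C[C@@](/C=C/C=C/c3ccccc3)(CC)[C@](C)(C(=O)OCC[Si](C)(C)C)[C@@H]12
F2 | step 5 | (3R,4E,6E,8E,10E)-7-ethyl-3,5-dimethyl-11-phenylundeca-4,6,8,10-tetraen-1-ol | OCC[C@@H](C)/C=C(C)/C=C(CC)/C=C/C=C/c1ccccc1
F3 | step 4 | tert-butyl (3R,4E,6E,8E)-7-ethyl-9-iodo-3,5-dimethylnona-4,6,8-trienoate | CC(C)(C)OC(=O)C[C@@H](C)/C=C(C)/C=C(CC)/C=C/I
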